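## Retrosynthetic overview

1. Target ⇒ photosensitised singlet-oxygen ene reaction of the 7(11)-en-8-one angelate (forms the C11–OOH bond and the Δ6 enone).
2. The C8 ketone ⇒ anodic, N-oxyl-mediated allylic C–H oxygenation of the isopropylidene alkene; the angelate ⇒ acylation of the 3β-OH; the isopropylidene ⇒ isomerisation of an isopropenyl group.
3. 3β,4α-Diol with 5α-H ⇒ 4-methyl-Δ4-3-ketone (dissolving-metal reduction, enolate hydroxylation, hydride reduction).
4. Bicyclic enone ⇒ Robinson annulation of dihydrocarvone with ethyl vinyl ketone. Ring B is bought as (S)-carvone; ring A is the only ring formed.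
5. Stereochemical relay: carvone C5 (later eudesmane C7) sets C10; C10 sets C5 and C4; these set C3; C7 is then erased.

Assumption: the SMILES is read as 3β-angeloyloxy-4α-hydroxy-11-hydroperoxy-5αH-eudesm-6-en-8-one, (3S,4S,5R,10R) in eudesmane numbering; β means the face of the C10 methyl.

## Route

Step 1
Reactants: 1 (S)-(+)-carvone
Product: 2 (2S,5S)-dihydrocarvone (trans-2-methyl-5-isopropenylcyclohexanone; carried on together with its C2 epimer)
Conditions: Zn dust, KOH, EtOH/H2O, reflux
Reagents that add atoms: none
Why: Zinc/alkali conjugate reduction saturates only the enone C=C and leaves the isopropenyl group and the purchased stereocentre untouched; the C2 epimer ratio does not matter because C2 is re-enolised in step 2.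

Step 2
Reactants: 2 (2S,5S)-dihydrocarvone; 3 ethyl vinyl ketone
Product: 6 (4aS,7S)-1,4a-dimethyl-7-(prop-1-en-2-yl)-4,4a,5,6,7,8-hexahydronaphthalen-2(3H)-one (7βH-eudesma-4,11-dien-3-one), via Michael adduct diketone 4 (not isolated), via aldol ketol 5 (not isolated)
Conditions: 3 (1.2 equiv), KOH (0.15 equiv), EtOH, −10 → 0 °C; then aq KOH, EtOH, reflux
Reagents that add atoms: ethyl vinyl ketone CCC(=O)C=C
Why: Robinson annulation; the more substituted enolate adds to the enone axially on the half-chair that keeps the isopropenyl group equatorial, so the new chain enters cis to isopropenyl and the methyl ends up trans to it (the known outcome in the enantiomeric series), which sets the quaternary C10 from the carvone stereocentre before aldol condensation closes ring A.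

Step 3
Reactants: 6 7βH-eudesma-4,11-dien-3-one
Product: 8 4α-hydroxy-5αH,7βH-eudesm-11-en-3-one, via lithium enolate 7 (not isolated)
Conditions: Li (2.5 equiv), NH3/THF, t-BuOH (1.0 equiv), −78 °C; isoprene; evaporate NH3; MoO5·pyridine·HMPA (1.5 equiv), THF, −40 → −20 °C; H2O work-up
Reagents that add atoms: MoO5·pyridine·HMPA (MoOPH) O=[Mo]12(OO1)OO2.c1ccncc1.CN(C)P(=O)(N(C)C)N(C)C
Why: Stork-type dissolving-metal enone reduction protonates C5 axially on the α-face (trans-decalin) and gives the regiodefined Δ3 lithium enolate, which the bulky peroxomolybdenum reagent hydroxylates (Vedejs enolate oxidation) at C4 from the α-face, opposite the syn-axial C10 methyl, to give 4α-OH/4β-Me.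

Step 4
Reactants: 8 4α-hydroxy-5αH,7βH-eudesm-11-en-3-one
Product: 9 5αH,7βH-eudesm-11-ene-3β,4α-diol
Conditions: NaBH4, MeOH, 0 °C
Reagents that add atoms: none
Why: Borohydride reduction; hydride adds axially from the α-face because the β-face is screened by the axial 4β-methyl, so the equatorial 3β-alcohol (trans to the 4α-OH) forms, as with 4,4-disubstituted 3-keto terpenoids.

Step 5
Reactants: 9 5αH,7βH-eudesm-11-ene-3β,4α-diol
Product: 10 5αH-eudesm-7(11)-ene-3β,4α-diol
Conditions: chloro[N,N'-ethylenebis(3,5-di-tert-butylsalicylideneiminato)]cobalt (5 mol %), PhSiH3 (10 mol %), benzene, 23 °C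
Reagents that add atoms: none
Why: Metal-hydride hydrogen-atom-transfer alkene isomerisation with an achiral trivalent cobalt salen complex; H-atom transfer to the CH2 terminus gives the tertiary C11 radical, divalent cobalt removes the weak tertiary C7–H, and the tetrasubstituted alkene is too hindered to react further, so the C7 stereocentre is erased after it has done its work.

Step 6
Reactants: 10 5αH-eudesm-7(11)-ene-3β,4α-diol; 11 angelic acid
Product: 12 4α-hydroxy-5αH-eudesm-7(11)-en-3β-yl angelate
Conditions: 11, 2,4,6-trichlorobenzoyl chloride, Et3N, toluene, 23 °C; then 10, toluene, 80 °C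
Reagents that add atoms: angelic acid C/C=C(/C)C(=O)O
Why: Yamaguchi-type mixed-anhydride esterification without a nucleophilic catalyst acylates the secondary equatorial 3β-OH only (the tertiary 4α-OH is inert) and is the standard way to make angelates without Z→E isomerisation to the tiglate.

Step 7
Reactants: 12 4α-hydroxy-5αH-eudesm-7(11)-en-3β-yl angelate
Product: 14 3β-angeloyloxy-4α-hydroxy-5αH-eudesm-7(11)-en-8-one, via allylic tert-butyl peroxide 13 (not isolated)
Conditions: tetrachloro-N-hydroxyphthalimide (20 mol %), pyridine (2 equiv), t-BuOOH (1.5 equiv), LiClO4 (0.1 M), acetone, reticulated vitreous carbon anode and cathode, undivided cell, constant current (10 mA per mmol, about 3 F/mol), 23 °C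
Reagents that add atoms: tert-butyl hydroperoxide CC(C)(C)OO
Why: Proposed new method: the anodically generated tetrachlorophthalimide-N-oxyl abstracts the axial 8β-H, which is aligned with the exocyclic π bond (the equally aligned 6β-H is shielded by the syn-axial C4 and C10 methyls, and the methyl C–H bonds are stronger), the allyl radical is trapped by t-BuOO• at its less hindered secondary C8 end so the tetrasubstituted C7=C11 bond is kept, and pyridine-induced Kornblum–DeLaMare-type elimination of peroxide 13 gives the α-isopropylidene ketone while H2 forms at the cathode; the closest known reaction type is the N-hydroxyphthalimide-mediated electrochemical allylic C–H oxidation of endocyclic di- and trisubstituted cycloalkenes to enones, which to my knowledge has not been shown on an exocyclic tetrasubstituted isopropylidene alkene with competing ring-CH2 and CH3 sites.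

Step 8
Reactants: 14 3β-angeloyloxy-4α-hydroxy-5αH-eudesm-7(11)-en-8-one
Product: 15 3β-angeloyloxy-4α-hydroxy-11-hydroperoxy-5αH-eudesm-6-en-8-one (CNP0161122.1)
Conditions: O2 (1 atm), meso-tetraphenylporphyrin (1 mol %), CH2Cl2, 0 °C, white LED irradiation; stop at full conversion
Reagents that add atoms: dioxygen O=O
Why: Schenck ene reaction of photosensitised singlet oxygen on the s-cis α-isopropylidene ketone; the gem-selectivity of enones puts oxygen on the β-carbon C11 and takes hydrogen from C6 (the ring CH2 geminal to the carbonyl), giving the conjugated Δ6-enone and the tertiary hydroperoxide with no new stereocentre, while the trisubstituted electron-poor angelate reacts much more slowly and the low-energy sensitiser cannot isomerise it.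

## Compound list

1 | (S)-(+)-carvone | CC1=CC[C@@H](CC1=O)C(C)=C | starting material
2 | (2S,5S)-dihydrocarvone (used with its C2 epimer) | C[C@H]1CC[C@@H](CC1=O)C(C)=C | intermediate
3 | ethyl vinyl ketone (pent-1-en-3-one) | CCC(=O)C=C | starting material
4 | (2S,5S)-2-methyl-2-(3-oxopentyl)-5-(prop-1-en-2-yl)cyclohexan-1-one, Michael adduct (not isolated) | CCC(=O)CC[C@]1(C)CC[C@@H](CC1=O)C(C)=C | intermediate
5 | 5-hydroxy-7βH-eudesm-11-en-3-one, aldol ketol (not isolated; C4 and C5 configuration not defined, lost on dehydration) | CC1C(=O)CC[C@]2(C)CC[C@H](C(C)=C)CC12O | intermediate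
6 | (4aS,7S)-1,4a-dimethyl-7-(prop-1-en-2-yl)-4,4a,5,6,7,8-hexahydronaphthalen-2(3H)-one (7βH-eudesma-4,11-dien-3-one; 10β-Me, 7α-isopropenyl) | CC1=C2C[C@@H](C(C)=C)CC[C@@]2(C)CCC1=O | intermediate
7 | lithium 5αH,7βH-eudesma-3,11-dien-3-olate (not isolated) | [Li+].[O-]C1=C(C)[C@@H]2C[C@@H](C(C)=C)CC[C@@]2(C)CC1 | intermediate
8 | (4S,5R,7S,10S)-4α-hydroxy-5αH,7βH-eudesm-11-en-3-one (4β-Me, 10β-Me) | O=C1CC[C@]2(C)CC[C@H](C(C)=C)C[C@H]2[C@]1(C)O | intermediate
9 | (3S,4S,5R,7S,10S)-5αH,7βH-eudesm-11-ene-3β,4α-diol | O[C@H]1CC[C@]2(C)CC[C@H](C(C)=C)C[C@H]2[C@]1(C)O | intermediate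
10 | (3S,4S,5R,10S)-5αH-eudesm-7(11)-ene-3β,4α-diol | O[C@H]1CC[C@]2(C)CCC(=C(C)C)C[C@H]2[C@]1(C)O | intermediate
11 | angelic acid ((Z)-2-methylbut-2-enoic acid) | C/C=C(/C)C(=O)O | starting material
12 | (3S,4S,5R,10S)-4α-hydroxy-5αH-eudesm-7(11)-en-3β-yl angelate | C/C=C(/C)C(=O)O[C@H]1CC[C@]2(C)CCC(=C(C)C)C[C@H]2[C@]1(C)O | intermediate
13 | 8-(tert-butylperoxy)-4α-hydroxy-5αH-eudesm-7(11)-en-3β-yl angelate (not isolated; C8 epimers) | C/C=C(/C)C(=O)O[C@H]1CC[C@]2(C)CC(OOC(C)(C)C)C(=C(C)C)C[C@H]2[C@]1(C)O | intermediate
14 | (3S,4S,5R,10R)-3β-angeloyloxy-4α-hydroxy-5αH-eudesm-7(11)-en-8-one | C/C=C(/C)C(=O)O[C@H]1CC[C@]2(C)CC(=O)C(=C(C)C)C[C@H]2[C@]1(C)O | intermediate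
15 | (3S,4S,5R,10R)-3β-angeloyloxy-4α-hydroxy-11-hydroperoxy-5αH-eudesm-6-en-8-one (CNP0161122.1) | C/C=C(/C)C(=O)O[C@H]1CC[C@]2(C)CC(=O)C(C(C)(C)OO)=C[C@H]2[C@]1(C)O | target

## Step count and risks

Total step count: 8. Longest linear sequence: 8 (fully linear from 1; 3 and 11 are bought).

Steps most likely to fail:

**Step 7 (the proposed new electrochemical oxygenation).** Possible failures are competing abstraction at C6 (giving the 6-ketone), trapping of the allyl radical at tertiary C11, and epoxidation of the electron-rich tetrasubstituted alkene by peroxyl radicals. The fallback uses known chemistry and also reorders the acylation. It sets out from diol 10, which is hydroxylated at C8 with SeO2 (0.5 equiv) and t-BuOOH in CH2Cl2 (ene reaction then [2,3]-sigmatropic shift, a pericyclic and not a radical pathway) to give 5αH-eudesm-7(11)-ene-3β,4α,8-triol F1 as a mixture of C8 epimers. MnO2 in CH2Cl2 then oxidises only the allylic 8-OH to give 3β,4α-dihydroxy-5αH-eudesm-7(11)-en-8-one F2. Angeloylation of the 3β-OH of F2 under the step 6 conditions brings the route back at 14.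

**Step 3 (one-pot reduction and enolate hydroxylation).** Possible failures are a low-yielding oxidation of the lithium enolate in the presence of lithium tert-butoxide, or erosion of face selectivity at C4 or C5 caused by the axial 7α-isopropenyl group. The fallback sets out from enone 6 and separates the two events. The Li/NH3 reduction is quenched with Me3SiCl/Et3N to give the isolable 3-(trimethylsilyloxy)-5αH,7βH-eudesma-3,11-diene F3. Rubottom oxidation of F3 with dimethyldioxirane (acetone/CH2Cl2, −40 °C), which epoxidises the electron-rich enol ether from the α-face much faster than the isopropenyl group, and citric acid/MeOH work-up return the route at 8.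

**Step 6 (angeloylation of a hindered alcohol).** Possible failures are sluggish acylation next to the quaternary carbinol and partial isomerisation to the tiglate at 80 °C. The fallback sets out from diol 10 and builds the Z-alkene on the substrate. The 3β-OH is coupled with 2-[bis(2,2,2-trifluoroethoxy)phosphoryl]propanoic acid (DCC, catalytic DMAP, CH2Cl2, 0 °C) to give 4α-hydroxy-5αH-eudesm-7(11)-en-3β-yl 2-[bis(2,2,2-trifluoroethoxy)phosphoryl]propanoate F4. Still–Gennari olefination of F4 (KN(SiMe3)2, 18-crown-6, THF, −78 °C, then acetaldehyde) gives the (Z)-2-methylbut-2-enoate and returns the route at 12.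

Further compounds
F1 | step 7 | 5αH-eudesm-7(11)-ene-3β,4α,8-triol (C8 epimers) | O[C@H]1CC[C@]2(C)CC(O)C(=C(C)C)C[C@H]2[C@]1(C)O
F2 | step 7 | 3β,4α-dihydroxy-5αH-eudesm-7(11)-en-8-one | O[C@H]1CC[C@]2(C)CC(=O)C(=C(C)C)C[C@H]2[C@]1(C)O
F3 | step 3 | 3-(trimethylsilyloxy)-5αH,7βH-eudesma-3,11-diene | C[Si](C)(C)OC1=C(C)[C@@H]2C[C@@H](C(C)=C)CC[C@@]2(C)CC1
F4 | step 6 | 4α-hydroxy-5αH-eudesm-7(11)-en-3β-yl 2-[bis(2,2,2-trifluoroethoxy)phosphoryl]propanoate (epimers at the phosphonate carbon) | CC(C(=O)O[C@H]1CC[C@]2(C)CCC(=C(C)C)C[C@H]2[C@]1(C)O)P(=O)(OCC(F)(F)F)OCC(F)(F)F
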